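**Retrosynthetic overview**

1. 31 ⇐ 25: the side chain C12–C16 comes from the C11 tosylate and an isoprenyl Grignard reagent; C11–OH and the C8 carbinol come from the C8=C9 alkene of 21 (formaldehyde ene reaction, hydroxyl-directed epoxidation, hydride opening).
2. 21 ⇐ 15 (C3 inverted through the enone) ⇐ 14: an enantioselective intramolecular Diels–Alder reaction of an achiral, acyclic tetraenal forms C5–C10 and C3–C4. Rings A and B are formed together in this one step (ring A as the cycloadduct ring, ring B as the tether ring); no ring exists before it.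
3. Enabling feature: ring A (C1–C2–C3–C4–C5–C10) carries its oxygen on C3 next to the quaternary C4 with the carbonyl-derived C18, so with a C1=C2 bond it is the adduct of the diene C10=C1–C2=C3(X) and the (E)-2-methyl enal C4=C5. C5–C10 is the bond shared by rings A and B, so tying C5 to C10 through C6–C7–C8=C9 lets the same bond close ring B.
4. 14 ⇐ 12 + formyl ylide 13; 12 ⇐ dienal 8 + CH2(Bpin)2; 8 ⇐ bromoacetal 1 + propyne + ethyl but-2-ynoate (tandem carbocupration/conjugate addition sets Z C8=C9 and E C10=C1).

Key step: step 7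

Remark: labdane numbering is used (C17 = methyl on C8, C18 = oxygenated carbon on C4, C19 = methyl on C4, C20 = methyl on C10; Bpin = 4,4,5,5-tetramethyl-1,3,2-dioxaborolan-2-yl; syn/anti = same/opposite face as C20). The (R)-oxazaborolidinium is assumed to leave the Cα-Si face of the bound enal open; if the sense is the opposite, its (S)-enantiomer is used and nothing else changes.

**Route**

Step 1
Reactants: 1 2-(2-bromoethyl)-1,3-dioxolane; 2 propyne; 3 ethyl but-2-ynoate
Product: 6 ethyl (2E,4Z)-7-(1,3-dioxolan-2-yl)-3,5-dimethylhepta-2,4-dienoate, via Grignard reagent 4 (not isolated), via (Z)-alkenylcopper 5 (not isolated)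
Conditions: Mg, Et2O/THF (10:1), 25 °C; CuBr·SMe2, Et2O/Me2S, −45 °C; propyne (2), −25 °C; then 3, −78 → −30 °C; aq. NH4Cl
Reagents that add atoms: none
Why: Normant carbocupration followed by organocopper conjugate addition: syn-addition of the alkylcopper to propyne puts the chain and copper cis (Z C8=C9), and syn-addition of this alkenylcopper to the alkynoate with protonation under retention puts C9 trans to the ester (E C10=C1).

Step 2
Reactants: 6 ethyl (2E,4Z)-7-(1,3-dioxolan-2-yl)-3,5-dimethylhepta-2,4-dienoate
Product: 7 (2E,4Z)-7-(1,3-dioxolan-2-yl)-3,5-dimethylhepta-2,4-dien-1-ol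
Conditions: i-Bu2AlH (2.2 equiv), CH2Cl2, −78 °C; aq. potassium sodium tartrate
Reagents that add atoms: none
Why: Hydride 1,2-reduction of the conjugated ester at low temperature gives the allylic alcohol and leaves the acetal and both double-bond geometries untouched.

Step 3
Reactants: 7 (2E,4Z)-7-(1,3-dioxolan-2-yl)-3,5-dimethylhepta-2,4-dien-1-ol
Product: 8 (2E,4Z)-7-(1,3-dioxolan-2-yl)-3,5-dimethylhepta-2,4-dienal
Conditions: MnO2 (excess), CH2Cl2, rt
Reagents that add atoms: none
Why: Allylic alcohol oxidation with MnO2 under neutral conditions should give the dienal without E/Z scrambling.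

Step 4
Reactants: 8 (2E,4Z)-7-(1,3-dioxolan-2-yl)-3,5-dimethylhepta-2,4-dienal; 9 bis(4,4,5,5-tetramethyl-1,3,2-dioxaborolan-2-yl)methane
Product: 11 2-[(1E,3E,5Z)-8-(1,3-dioxolan-2-yl)-4,6-dimethylocta-1,3,5-trien-1-yl]-4,4,5,5-tetramethyl-1,3,2-dioxaborolane, via lithiated diborylmethane 10 (not isolated)
Conditions: lithium 2,2,6,6-tetramethylpiperidide (from the amine and n-BuLi), THF, 0 °C; then 8, −78 → 0 °C; H2O
Reagents that add atoms: none
Why: Boron-Wittig olefination: the α-diboryl carbanion adds to the aldehyde and syn B–O elimination gives the (E)-alkenylboronate, which fixes boron in the outside position of the diene.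

Step 5
Reactants: 11 2-[(1E,3E,5Z)-8-(1,3-dioxolan-2-yl)-4,6-dimethylocta-1,3,5-trien-1-yl]-4,4,5,5-tetramethyl-1,3,2-dioxaborolane
Product: 12 (4Z,6E,8E)-4,6-dimethyl-9-(Bpin)nona-4,6,8-trienal
Conditions: pyridinium p-toluenesulfonate (0.2 equiv), acetone/H2O (10:1), 50 °C
Reagents that add atoms: water, O
Why: Acid-catalysed acetal hydrolysis frees the aldehyde under conditions mild enough for the pinacol boronate and the Z-alkene.

Step 6
Reactants: 12 (4Z,6E,8E)-4,6-dimethyl-9-(Bpin)nona-4,6,8-trienal; 13 2-(triphenyl-λ5-phosphanylidene)propanal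
Product: 14 (2E,6Z,8E,10E)-2,6,8-trimethyl-11-(Bpin)undeca-2,6,8,10-tetraenal
Conditions: toluene, 60 °C, 2,6-di-tert-butyl-4-methylphenol (trace); used without delay
Reagents that add atoms: none
Why: Wittig olefination with the stabilised formyl ylide gives the (E)-2-methyl-2-enal, and the temperature is kept below that needed for uncatalysed cycloaddition.

Step 7
Reactants: 14 (2E,6Z,8E,10E)-2,6,8-trimethyl-11-(Bpin)undeca-2,6,8,10-tetraenal
Product: 15 (3S,4S,5S,10S)-bicyclic aldehyde: decalin core with C1=C2 and C8=C9 double bonds, methyls C17, C19, C20, CHO (C18) on C4 and Bpin on C3; 5-H anti to C20, CHO and Bpin both syn to 5-H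
Conditions: (R)-3,3-diphenyl-1-(2-methylphenyl)tetrahydro-1H,3H-pyrrolo[1,2-c][1,3,2]oxazaborole (20 mol %) protonated with (CF3SO2)2NH (18 mol %), CH2Cl2 (0.01 M), −78 → −40 °C; quenched cold with Et3N and used crude in step 8
Reagents that add atoms: none
Why: The protonated oxazaborolidine binds the formyl oxygen of the s-trans enal, and the LUMO-lowered 2-methyl enal undergoes an asynchronous, concerted normal-demand [4+2] cycloaddition with the terminal diene C10=C1–C2=C3, the C5–C10 bond running ahead of C3–C4; the closest known reaction type is the chiral oxazaborolidinium-catalysed intramolecular Diels–Alder reaction of (2E)-trienals to trans-fused bicycles. Ring A is closed as the new cyclohexene by the cycloaddition itself (bonds C5–C10 and C3–C4, new C1=C2), and ring B is closed by the same C5–C10 bond as the six-membered tether ring of a fused (type 1) cyclisation, the four-atom tether C6–C7–C8=C9 joining the dienophile carbon C5 to the diene terminus C10. C4 is set by the E geometry of the enal (suprafacial addition keeps CHO cis to 5-H); C5 and C10 become trans because the Lewis-acid-bound formyl group sits endo, which places 5-H endo and the tether exo, so that C9 and C6 end on opposite faces of ring A; C3 follows from the E geometry of the alkenylboronate (boron cis to the formyl group). The absolute sense of all four centres is controlled by the catalyst, which shields one face of the bound enal. The step needs endo over exo selectivity, one enal face and reaction at the terminal diene only: Lewis-acid activation strengthens the endo preference, the chiral pocket gives the facial bias, and the other diene C8=C9–C10=C1 cannot react because its two-atom link to C5 would demand a four-membered ring. The inside C20 methyl on C10 slows the reaction but becomes the angular methyl, and the matched polarity (C10 onto the enal β-carbon C5) keeps the hindered bond formation feasible at low temperature.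

Step 8
Reactants: 15 bicyclic aldehyde
Product: 17 3,18-diol: as 15 with CH2OH in place of CHO and OH in place of Bpin (3-OH anti to C20, cis to C18), via hydroxymethyl allylboronate 16 (not isolated)
Conditions: NaBH4, MeOH/THF, −20 °C; then 30 % H2O2, 3 M NaOH, 0 °C
Reagents that add atoms: hydrogen peroxide, OO
Why: Hydride reduction of the neopentyl aldehyde, then oxidation of the allylic C–B bond (1,2-boronate migration with retention, no allylic shift), gives the diol and removes the carbonyl before it can react with the allylboronate.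

Step 9
Reactants: 17 3,18-diol
Product: 18 18-O-tert-butyldimethylsilyl ether of 17
Conditions: TBSCl (1.05 equiv), imidazole, DMF, 0 °C
Reagents that add atoms: tert-butyldimethylsilyl chloride, CC(C)(C)[Si](C)(C)Cl
Why: Silylation is selective for the primary hydroxyl because the C3 hydroxyl is secondary, axial and flanked by the quaternary C4.

Step 10
Reactants: 18 18-O-silyl allylic alcohol
Product: 19 1,8(9)-dien-3-one (enone C1=C2–C3=O) with 18-OTBS
Conditions: 1,1,1-triacetoxy-1,1-dihydro-1,2-benziodoxol-3(1H)-one (DMP), NaHCO3, CH2Cl2, rt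
Reagents that add atoms: none
Why: Periodinane oxidation of the allylic alcohol gives the enone and erases the C3 centre, whose configuration from the cycloaddition is opposite to that of the target.

Step 11
Reactants: 19 enone
Product: 21 (3R,4S,5S,10S)-8(9)-en-3-ol with 18-OTBS; 3-OH equatorial, syn to C20 and trans to C18, via saturated ketone 20 (not isolated)
Conditions: H2 (1 atm), Pd/C (5 %), EtOAc, rt; filter; then NaBH4, MeOH, 0 °C
Reagents that add atoms: none
Why: Catalytic hydrogenation saturates the conjugated C1=C2 bond faster than the hindered trisubstituted C8=C9 bond, and NaBH4 then attacks C3 axially, on the face away from the axial C19 methyl, to give the equatorial 3-hydroxyl.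

Step 12
Reactants: 21 8(9)-en-3-ol
Product: 22 9-(hydroxymethyl)-8(17)-ene: C11–OH on C9 anti to C20, exocyclic C8=C17
Conditions: paraformaldehyde (3 equiv), Me2AlCl (4 equiv), CH2Cl2, −78 → 0 °C
Reagents that add atoms: formaldehyde (from paraformaldehyde), C=O
Why: Lewis-acid-promoted carbonyl-ene reaction: formaldehyde bonds to the less substituted alkene carbon C9 on the face opposite the angular C20 methyl (axial attack), so the former vinylic hydrogen ends syn to C20 and C11 anti, while a C17 hydrogen is transferred to give the exocyclic alkene.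

Step 13
Reactants: 22 homoallylic alcohol
Product: 23 8,17-epoxide with the oxygen anti to C20 and cis to C11
Conditions: VO(acac)2 (5 mol %), t-BuOOH (1.5 equiv), toluene, 0 °C → rt
Reagents that add atoms: tert-butyl hydroperoxide, CC(C)(C)OO
Why: Hydroxyl-directed epoxidation: the vanadate ester of the homoallylic C11 hydroxyl delivers oxygen to the alkene face syn to C11, which is also the face away from C20, so O8 and C11 become cis.

Step 14
Reactants: 23 spiro-epoxide
Product: 24 3,8,11-triol with 18-OTBS: tertiary 8-OH anti to C20, C17 methyl syn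
Conditions: LiAlH4, THF, 0 °C → rt
Reagents that add atoms: none
Why: Hydride opens the spiro-epoxide by SN2 attack at the primary carbon C17, leaving the C8–O bond untouched and creating the C17 methyl and the tertiary alcohol.

Step 15
Reactants: 24 triol
Product: 25 11-O-p-toluenesulfonate of 24
Conditions: TsCl (1.1 equiv), pyridine, 0 °C
Reagents that add atoms: p-toluenesulfonyl chloride, Cc1ccc(cc1)S(Cl)(=O)=O
Why: Sulfonylation is selective for the only primary hydroxyl; the secondary C3 and tertiary C8 hydroxyls are too hindered to react at 0 °C.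

Step 16
Reactants: 25 11-tosylate; 26 isoprene
Product: 29 18-O-TBS-labda-13(16),14-diene-3,8,18-triol (side chain CH2CH2C(=CH2)CH=CH2 on C9), via isoprenylpotassium 27 (not isolated), via isoprenylmagnesium bromide 28 (not isolated)
Conditions: 26 (excess), lithium 2,2,6,6-tetramethylpiperidide (from the amine and n-BuLi), KOtBu, THF, −78 → −50 °C; MgBr2·OEt2; then 25, Li2CuCl4 (5 mol %), −78 → 0 °C; aq. NH4Cl
Reagents that add atoms: none
Why: Allylic metallation of isoprene at its methyl group gives the symmetrical 2-vinylallyl anion, and copper-catalysed sp3–sp3 coupling of its Grignard form with the primary tosylate builds C11–C12 while the two free hydroxyls are carried as unreactive magnesium alkoxides.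

Step 17
Reactants: 29 diene triol monosilyl ether
Product: 30 3-O-acetate of 29
Conditions: Ac2O, 4-(dimethylamino)pyridine (0.1 equiv), pyridine, rt
Reagents that add atoms: acetic anhydride, CC(=O)OC(C)=O
Why: Acylation under nucleophilic catalysis takes place only at the secondary C3 hydroxyl because the C8 hydroxyl is tertiary and shielded.

Step 18
Reactants: 30 3-acetate 18-silyl ether
Product: 31 (3R,4S,5S,8S,9R,10R)-3-acetoxylabda-13(16),14-diene-8,18-diol (CNP0313672.1)
Conditions: HF·pyridine, pyridine/THF, 0 °C
Reagents that add atoms: none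
Why: Fluoride-mediated desilylation under buffered acidic conditions frees the C18 hydroxyl without the base-promoted acetyl shift from O3 to O18.

**Compound list**

1 | 2-(2-bromoethyl)-1,3-dioxolane | BrCCC1OCCO1 | starting material
2 | propyne | CC#C | starting material
3 | ethyl but-2-ynoate | CCOC(=O)C#CC | starting material
4 | [2-(1,3-dioxolan-2-yl)ethyl]magnesium bromide | Br[Mg]CCC1OCCO1 | intermediate
5 | (Z)-[4-(1,3-dioxolan-2-yl)-2-methylbut-1-en-1-yl]copper | [Cu]/C=C(C)\CCC1OCCO1 | intermediate
6 | ethyl (2E,4Z)-7-(1,3-dioxolan-2-yl)-3,5-dimethylhepta-2,4-dienoate | CCOC(=O)/C=C(C)/C=C(C)\CCC1OCCO1 | intermediate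
7 | (2E,4Z)-7-(1,3-dioxolan-2-yl)-3,5-dimethylhepta-2,4-dien-1-ol | OC/C=C(C)/C=C(C)\CCC1OCCO1 | intermediate
8 | (2E,4Z)-7-(1,3-dioxolan-2-yl)-3,5-dimethylhepta-2,4-dienal | O=C/C=C(C)/C=C(C)\CCC1OCCO1 | intermediate
9 | bis(4,4,5,5-tetramethyl-1,3,2-dioxaborolan-2-yl)methane | CC1(C)OB(CB2OC(C)(C)C(C)(C)O2)OC1(C)C | starting material
10 | lithio-bis(pinacolboryl)methane | [Li]C(B1OC(C)(C)C(C)(C)O1)B1OC(C)(C)C(C)(C)O1 | intermediate
11 | 2-[(1E,3E,5Z)-8-(1,3-dioxolan-2-yl)-4,6-dimethylocta-1,3,5-trien-1-yl]-4,4,5,5-tetramethyl-1,3,2-dioxaborolane | CC1(C)OB(/C=C/C=C(C)/C=C(C)\CCC2OCCO2)OC1(C)C | intermediate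
12 | (4Z,6E,8E)-4,6-dimethyl-9-(Bpin)nona-4,6,8-trienal | CC1(C)OB(/C=C/C=C(C)/C=C(C)\CCC=O)OC1(C)C | intermediate
13 | 2-(triphenyl-λ5-phosphanylidene)propanal | CC(C=O)=P(c1ccccc1)(c1ccccc1)c1ccccc1 | starting material
14 | (2E,6Z,8E,10E)-2,6,8-trimethyl-11-(Bpin)undeca-2,6,8,10-tetraenal | CC1(C)OB(/C=C/C=C(C)/C=C(C)\CC/C=C(C)/C=O)OC1(C)C | intermediate
15 | (3S,4S,5S,10S)-3-Bpin-1,8(9)-diene-18-al cycloadduct | C[C@@]12C=C[C@H](B3OC(C)(C)C(C)(C)O3)[C@](C)(C=O)[C@H]1CCC(C)=C2 | intermediate
16 | 3-Bpin-1,8(9)-dien-18-ol | C[C@@]12C=C[C@H](B3OC(C)(C)C(C)(C)O3)[C@](C)(CO)[C@H]1CCC(C)=C2 | intermediate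
17 | 1,8(9)-diene-3,18-diol (3-OH anti to C20) | C[C@@]12C=C[C@H](O)[C@](C)(CO)[C@H]1CCC(C)=C2 | intermediate
18 | 18-O-TBS ether of 17 | C[C@@]12C=C[C@H](O)[C@](C)(CO[Si](C)(C)C(C)(C)C)[C@H]1CCC(C)=C2 | intermediate
19 | 18-OTBS-1,8(9)-dien-3-one | C[C@@]12C=CC(=O)[C@](C)(CO[Si](C)(C)C(C)(C)C)[C@H]1CCC(C)=C2 | intermediate
20 | 18-OTBS-8(9)-en-3-one | C[C@@]12CCC(=O)[C@](C)(CO[Si](C)(C)C(C)(C)C)[C@H]1CCC(C)=C2 | intermediate
21 | (3R,4S,5S,10S)-18-OTBS-8(9)-en-3-ol (3-OH syn to C20) | C[C@@]12CC[C@@H](O)[C@](C)(CO[Si](C)(C)C(C)(C)C)[C@H]1CCC(C)=C2 | intermediate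
22 | 18-OTBS-8(17)-ene-3,11-diol (C11 anti to C20) | C[C@@]12CC[C@@H](O)[C@](C)(CO[Si](C)(C)C(C)(C)C)[C@H]1CCC(=C)[C@@H]2CO | intermediate
23 | 18-OTBS-8,17-epoxy-3,11-diol (epoxide O cis to C11) | C[C@@]12CC[C@@H](O)[C@](C)(CO[Si](C)(C)C(C)(C)C)[C@H]1CC[C@@]3(CO3)[C@@H]2CO | intermediate
24 | 18-OTBS-3,8,11-triol | C[C@@]12CC[C@@H](O)[C@](C)(CO[Si](C)(C)C(C)(C)C)[C@H]1CC[C@](C)(O)[C@@H]2CO | intermediate
25 | 11-O-tosyl-18-OTBS-3,8-diol | C[C@@]12CC[C@@H](O)[C@](C)(CO[Si](C)(C)C(C)(C)C)[C@H]1CC[C@](C)(O)[C@@H]2COS(=O)(=O)c3ccc(C)cc3 | intermediate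
26 | isoprene (2-methylbuta-1,3-diene) | C=CC(C)=C | starting material
27 | (2-methylidenebut-3-en-1-yl)potassium | [K]CC(=C)C=C | intermediate
28 | (2-methylidenebut-3-en-1-yl)magnesium bromide | Br[Mg]CC(=C)C=C | intermediate
29 | 18-O-TBS-labda-13(16),14-diene-3,8,18-triol | C[C@@]12CC[C@@H](O)[C@](C)(CO[Si](C)(C)C(C)(C)C)[C@H]1CC[C@](C)(O)[C@@H]2CCC(=C)C=C | intermediate
30 | 3-O-acetyl-18-O-TBS-labda-13(16),14-diene-3,8,18-triol | C[C@@]12CC[C@@H](OC(C)=O)[C@](C)(CO[Si](C)(C)C(C)(C)C)[C@H]1CC[C@](C)(O)[C@@H]2CCC(=C)C=C | intermediate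
31 | (3R,4S,5S,8S,9R,10R)-3-acetoxylabda-13(16),14-diene-8,18-diol | C[C@@]12CC[C@@H](OC(C)=O)[C@](C)(CO)[C@H]1CC[C@](C)(O)[C@@H]2CCC(=C)C=C | target

**Step count and risks**

Total steps: 18. Longest linear sequence: 18 (all other components are commercial).

Steps most likely to fail:

Step 7 (key cycloaddition). The catalyst may discriminate poorly between the enal faces, the exo (cis-fused) mode may compete because of the inside methyl on the diene, or the acid may destroy the triene (protodeboronation, cationic oligomerisation) before cyclisation. Fallback, from 12: Wittig olefination with ethyl 2-(triphenylphosphoranylidene)propanoate should give the ethyl (2E)-tetraenoate F1. An uncatalysed thermal intramolecular Diels–Alder reaction (toluene, 150–170 °C, sealed tube) should then give the racemic trans-fused ester F2, which has no free aldehyde next to the allylboronate. LiAlH4 followed by H2O2/NaOH gives racemic 17. Esterification of its primary hydroxyl with (R)-O-acetylmandelic acid (dicyclohexylcarbodiimide, 4-(dimethylamino)pyridine) gives two diastereomeric esters, from which the mandelate ester F3 is separated by chromatography or crystallisation. K2CO3/MeOH returns enantiopure 17, where the route is rejoined.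

Step 12 (ene reaction). Attack at the neopentyl-type C9 may be too slow, the proton may be lost from C7 instead of C17, or chloride may capture the C8 cation. Fallback, from 21: the far more electrophilic ethyl glyoxylate (SnCl4, CH2Cl2, −78 °C) is used as the enophile and should give the α-hydroxy ester F4 (mixture at the carbinol carbon). LiAlH4 gives the 1,2-diol F5. NaIO4 cleavage gives the aldehyde F6, which is reduced in the same flask with NaBH4 at 0 °C before C9 can epimerise; the product is 22.

Step 16 (side-chain coupling). E2 elimination, or intramolecular O-alkylation by the C8 alkoxide (oxetane formation), may outpace the copper-catalysed substitution at the β-branched primary carbon. Fallback, from 25: NaI in acetone gives the primary iodide F7. Radical allylation under neutral conditions with the isoprenyl stannane F8 (tributyl(2-methylidenebut-3-en-1-yl)stannane, made from 27 and Bu3SnCl), azobisisobutyronitrile, benzene, 80 °C (Keck allylation: the C11 radical adds to the CH2= terminus of the stannane and expels the stannyl radical) should give 29 directly, the free hydroxyls being inert.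

Further compounds
F1 | step 7 | ethyl (2E,6Z,8E,10E)-2,6,8-trimethyl-11-(Bpin)undeca-2,6,8,10-tetraenoate | CC1(C)OB(/C=C/C=C(C)/C=C(C)\CC/C=C(C)/C(=O)OCC)OC1(C)C
F2 | step 7 | racemic ethyl ester analogue of 15 (one enantiomer drawn) | C[C@@]12C=C[C@H](B3OC(C)(C)C(C)(C)O3)[C@](C)(C(=O)OCC)[C@H]1CCC(C)=C2
F3 | step 7 | 18-O-[(R)-O-acetylmandeloyl] ester of 17 | C[C@@]12C=C[C@H](O)[C@](C)(COC(=O)[C@H](OC(C)=O)c3ccccc3)[C@H]1CCC(C)=C2
F4 | step 12 | ethyl 2-hydroxy-2-(C9-yl)acetate ene adduct of 21 (8(17)-ene, carbinol centre unassigned) | C[C@@]12CC[C@@H](O)[C@](C)(CO[Si](C)(C)C(C)(C)C)[C@H]1CCC(=C)[C@@H]2C(O)C(=O)OCC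
F5 | step 12 | 1,2-diol from F4 | C[C@@]12CC[C@@H](O)[C@](C)(CO[Si](C)(C)C(C)(C)C)[C@H]1CCC(=C)[C@@H]2C(O)CO
F6 | step 12 | C11 aldehyde (9-formyl-8(17)-ene) | C[C@@]12CC[C@@H](O)[C@](C)(CO[Si](C)(C)C(C)(C)C)[C@H]1CCC(=C)[C@@H]2C=O
F7 | step 16 | 11-iodo-18-OTBS-3,8-diol | C[C@@]12CC[C@@H](O)[C@](C)(CO[Si](C)(C)C(C)(C)C)[C@H]1CC[C@](C)(O)[C@@H]2CI
F8 | step 16 | tributyl(2-methylidenebut-3-en-1-yl)stannane | CCCC[Sn](CCCC)(CCCC)CC(=C)C=C
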